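**Two amounts.** The ratio to watch in this flask is the free catalyst charged over that charge less a dead charge, the intercept read below.

all flasks: starting material 20 mM
- winter: free catalyst 0.45 mM; added ligand 0.73 mM; run made earlier
- autumn: free catalyst 0.68 mM; added ligand 0.73 mM; run made earlier
- dawn: free catalyst 0.90 mM; added ligand 1.1 mM; run made earlier
- flask: free catalyst 0.90 mM; added ligand 0.73 mM

| run | time / d | target / % | starting material / % |
|---|---|---|---|
| winter | 1.04 | 8.4 | 89.9 |
| winter | 3.00 | 23.5 | 77.0 |
| winter | 6.00 | 42.3 | 57.4 |
| winter | 8.00 | 53.2 | 46.7 |
| winter | 12.0 | 69.1 | 31.4 |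
| autumn | 1.04 | 13.5 | 85.8 |
| autumn | 3.00 | 36.0 | 63.1 |
| autumn | 6.00 | 60.9 | 39.7 |
| autumn | 8.00 | 73.2 | 27.1 |
| autumn | 12.0 | 87.9 | 12.4 |
| dawn | 2.50 | 33.7 | 66.2 |
| dawn | 5.00 | 58.0 | 42.9 |
| dawn | 8.00 | 76.6 | 23.4 |
| dawn | 10.0 | 83.9 | 15.6 |
| dawn | 12.0 | 89.3 | 10.2 |

(each reading ± 0.5 percentage points)

- apparent order in free catalyst when 20% of the starting material are converted (percent change of the rate of making target for one percent more free catalyst charged)
- factor on the rate of making target when 20% of the starting material are converted if free catalyst is charged twice over

**Mean constants.** Each drifting curve is replaced by its mean pseudo-first-order constant: minus the logarithm of the fraction of starting material left, divided by time. At 8.00 d, winter gives 0.0952 d⁻¹ and autumn 0.163 d⁻¹, both at the same added ligand. The constant grows by a factor of 1.71 for a factor of 1.51 in c(free catalyst), a stronger rise, so the line through the two runs reaches zero at a positive charge. That intercept is 0.128 mM, the dead charge, a feature of the line and not a measured amount.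

**The reckoning.** On this line, the order is c(free catalyst) over c(free catalyst) minus the dead charge. My reckoning for the flask is 1.17, and doubling gives 2.17. Taking the means at 6.00 d and 12.0 d instead gives orders of 1.13 and 1.22, a spread that holds the error of using a mean together with the scatter of the readings.

**The result.** The forecast gives 1.05 and 2.1, expecting that the excess “should fade at higher catalyst”. The flask gives 1.2 and 2.38.

    catalyst intermediate B → free catalyst + target (k = 1.40 h⁻¹)
    starting material + free catalyst ⇌ catalyst intermediate A (K = 60.0 M⁻¹, k = 54.0 M⁻¹ h⁻¹)
    catalyst intermediate A ⇌ catalyst intermediate B (K = 0.760, k = 20.0 h⁻¹)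
    free catalyst + added ligand ⇌ idle complex, settled at all times (K = 3100 M⁻¹)

**Idle complex.** Read backwards on the same line, the flask's order corresponds to a dead charge of 0.175 mM. A dead charge of zero makes the ratio one. With the association of free catalyst and added ligand to idle complex taken away, the flask's order falls from 1.2 to 1.0.

The numbers in the tables stem from a simulated flask for substances that don't exist; noise was put on by code.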